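Temperature is what differs between these flasks: the charges and the time are the same.

all flasks: left-handed substrate 0.29 M; solid reagent 1.20 equiv; free catalyst 12 mol%; right-handed substrate 0.29 M; time 1.0 min

| flask | remark | temperature |
|---|---|---|
| north-west | at 20 °C until 12 s, from then on at 60 °C |  |
| north |  | 40 °C |
| north-east |  | 60 °C |
| south-west |  | 20 °C |

    free catalyst + left-handed substrate ⇌ catalyst intermediate A (K1 = 4.1 M⁻¹, k1 = 10.1 M⁻¹ s⁻¹, Ea1 = 59.0 kJ mol⁻¹, ΔH1 = 18.0 kJ mol⁻¹)
    solid reagent ⇌ partner, rate k2*(cs2 - [partner]) while solid is left; crystals form when [partner] > cs2 (cs2 = 0.067 M, k2 = 0.0591 s⁻¹)
    partner + catalyst intermediate A → free catalyst + left-handed product (k3 = 17.3 M⁻¹ s⁻¹, Ea3 = 45.0 kJ mol⁻¹)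
    free catalyst + right-handed substrate ⇌ catalyst intermediate B (K4 = 0.69 M⁻¹, k4 = 91.2 M⁻¹ s⁻¹, Ea4 = 44.0 kJ mol⁻¹, ΔH4 = −62.0 kJ mol⁻¹)
    partner + catalyst intermediate B → free catalyst + right-handed product (k5 = 6.01 M⁻¹ s⁻¹, Ea5 = 38.0 kJ mol⁻¹)
    (constants at 40 °C)

- free catalyst is single-handed; left-handed substrate and right-handed substrate are mirror images of each other, charged as a racemate, each of them at the stated concentration
- solid reagent is a solid; its amount is given per volume of the solution
- the constants hold at 40 °C; other temperatures follow from the activation energies and enthalpies
- at the start none of the solid reagent is in solution
- an excess is the difference of the two amounts in percent of their sum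
- an excess is below zero if the other one leads

- the best flask by excess of left-handed product over right-handed product; "all alike" if 1.5 percentage points covers them all (north-west / north / north-east / south-west / all alike)
- excess of left-handed product over right-handed product at the end, north-west
- excess of left-handed product over right-handed product at the end, north
- excess of left-handed product over right-handed product at the end, north-east
- excess of left-handed product over right-handed product at the end, south-west

Bench note, written before any run:

1. Know what is in the flask: racemic substrate, single-handed catalyst, and solid reagent with none of it dissolved.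

2. For north and north-east, freeze c(partner) near zero as an estimate. The solid then dissolves at a steady 0.00396 M s⁻¹, which gives 0.238 M over 1.0 min, or 81.9 % of the left-handed substrate. Count that supply as left-handed product.

3. Treat both binding steps as equilibria. At 40 °C, catalyst intermediate A falls back at 2.46 s⁻¹, faster than partner at its solubility consumes it, 1.16 s⁻¹. Catalyst intermediate B falls back at 132 s⁻¹, faster than partner at its solubility consumes it, 0.403 s⁻¹.

4. Use the selectivity factor q: binding constant times partner-step rate constant for the left-handed substrate, over the same product for the right-handed substrate. At 40 °C, 17.1. Its enthalpies and activation energies combine to 87.0 kJ mol⁻¹, so at 60 °C q is 127, higher than at 40 °C.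

5. Expect this at the end. The logarithmic loss of left-handed substrate is 1.71, and the right-handed substrate loses that divided by q. North then has 0.0276 M of right-handed product, an excess of 79.2 %. North-east has 0.00388 M, an excess of 96.8 %. My reckoning stops here: it does not cover the cold periods of north-west and south-west.

6. Do not touch the bath: from north to north-east, q changes 7.43-fold. Keep the change in north-west at 12 s.

The forecast names north-east and reasons that “Dissolution limits the supply of partner”. It gives 92.3 % (89 % to 95 %) for north-west, 83 % (78 % to 87 %) for north, 96.9 % (95.5 % to 98 %) for north-east and 19.5 % (15 % to 25 %) for south-west. Its factor at 60 °C is 120, and its north excess of 83 % is higher than my 79.2 %.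

The simulation gives north-east as best, with 92.2 % for north-west, 82.5 % for north, 96.8 % for north-east and 18.7 % for south-west.

In north-east, 24 % of the left-handed substrate is left at 1.00 min. With q, that gives right-handed product at 0.559 % of both substrates charged, and the flask holds 0.584 %. Repeat the reckoning on the neighbour, south-west run at 35 °C. There q is 9.95, which gives 0.0458 M of right-handed product and an excess of 67.7 %. The flask gives 73.5 %, with left-handed product at 24.6 % and right-handed product at 3.76 % of both substrates charged.

(All constants were set for the occasion; what happens was integrated by code.)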